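**Retrosynthetic overview**

1. The strategy rests on one array in the 14-membered ring: the C10 carbinol, the E C11=C12 alkene with its C12 methyl, and the C13 methylene. This is what 1,4-opening of a C10–C11 oxirane bearing an isopropenyl group leaves behind, so the carbocycle is closed last, at C13–C14, by palladium-catalysed alkylation of a C14 bis(phenylsulfonyl) carbanion.
2. The open-chain precursor gets its trans (10S,11S) vinyl oxirane from a Felkin–Anh isopropenyl addition to a C11 aldehyde followed by closure from the C10 oxygen with inversion at C11. Its cis (7S,8R) oxirane comes from C10-hydroxyl-directed vanadium epoxidation of a Z C7=C8 alkene.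
3. C8–C9 is formed by a Z-alkenyllithium (from an iodo-Wittig reaction on a C7 aldehyde) opening a glycidyl ether made from (R)-glycidol, which supplies C9–C11 and the C10 stereocentre.
4. C1 (R) is set by oxazolidinone titanium enolate alkylation with PhSCH2Cl, which brings in C14 already bonded to sulfur. C15 comes from the acyl carbon by double methyl addition, and C2–C7 with the Z C3=C4 alkene come from neryl acetate.
5. Rings form in the order C7–C8 oxirane, C10–C11 oxirane, then the 14-membered carbocycle (the C10–C11 oxirane opens in that step). Desulfonylation and C10 acetylation follow.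

Key step: step 22

Remark: cembrane locants are used for all open-chain intermediates (C1 carries C15 with its two methyl groups, C14 carries sulfur, C13 is the isopropenyl methylene). The directed epoxidation in step 15 is assumed to follow the chair-like vanadate model and give the 1,3-syn product.

**Route**

Step 1
Reactants: 1 neryl acetate
Product: 3 (2Z)-3-methyl-6-oxohex-2-en-1-yl acetate, via secondary ozonide 2 (not isolated)
Conditions: O3 (1 equiv), CH2Cl2, −78 °C; then Me2S, −78 °C → rt
Reagents that add atoms: ozone ([O-][O+]=O)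
Why: Ozonolysis with reductive work-up, in which the allylic acetate lowers the electron density of the C3=C4 alkene so that one equivalent of ozone should cleave only the remote isopropylidene alkene and Me2S reduces the ozonide to the C7 aldehyde.

Step 2
Reactants: 3 (2Z)-3-methyl-6-oxohex-2-en-1-yl acetate
Product: 4 (2Z,6Z)-7-iodo-3-methylocta-2,6-dien-1-yl acetate
Conditions: EtPPh3I, n-BuLi, THF, 0 °C; I2, −78 °C; NaN(SiMe3)2, −20 °C; then 3, −78 → −20 °C
Reagents that add atoms: ethyltriphenylphosphonium iodide (CC[P+](c1ccccc1)(c1ccccc1)c1ccccc1.[I-]); iodine (II)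
Why: Stork–Zhao-type Wittig olefination with the α-iodo ylide Ph3P=C(I)CH3 made in the flask, which under kinetic control is expected to place iodine cis to the chain and give the Z-iodoalkene that fixes the later cis relationship of C6 and C9.

Step 3
Reactants: 4 (2Z,6Z)-7-iodo-3-methylocta-2,6-dien-1-yl acetate
Product: 5 (2Z,6Z)-7-iodo-3-methylocta-2,6-dien-1-ol
Conditions: K2CO3 (cat.), MeOH, 0 °C → rt
Reagents that add atoms: none
Why: Base-catalysed transesterification of the acetate in methanol, to which the iodoalkene and both alkene geometries are inert.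

Step 4
Reactants: 5 (2Z,6Z)-7-iodo-3-methylocta-2,6-dien-1-ol
Product: 6 (2Z,6Z)-1-bromo-7-iodo-3-methylocta-2,6-diene
Conditions: CBr4, PPh3, CH2Cl2, −20 → 0 °C
Reagents that add atoms: carbon tetrabromide (BrC(Br)(Br)Br)
Why: Appel reaction, in which bromide displaces the alkoxyphosphonium group at the primary allylic carbon under neutral conditions at low temperature so that the Z C3=C4 geometry should be kept.

Step 5
Reactants: 6 (2Z,6Z)-1-bromo-7-iodo-3-methylocta-2,6-diene
Product: 7 ethyl (4Z,8Z)-9-iodo-5-methyldeca-4,8-dienoate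
Conditions: EtOAc, LiN(iPr)2, THF, −78 °C; then 6, DMPU, −78 → −40 °C
Reagents that add atoms: ethyl acetate (CCOC(C)=O)
Why: SN2 alkylation of the lithium enolate of ethyl acetate by the primary allylic bromide adds C1 and C15 without allylic transposition, an excess of enolate limiting double alkylation.

Step 6
Reactants: 7 ethyl (4Z,8Z)-9-iodo-5-methyldeca-4,8-dienoate
Product: 8 (4Z,8Z)-9-iodo-5-methyldeca-4,8-dienoic acid
Conditions: LiOH·H2O, THF/MeOH/H2O, rt; then 1 M HCl
Reagents that add atoms: lithium hydroxide ([Li+].[OH-])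
Why: Saponification of the ethyl ester by hydroxide followed by acidification, with no effect on the iodoalkene.

Step 7
Reactants: 8 (4Z,8Z)-9-iodo-5-methyldeca-4,8-dienoic acid; 9 (R)-4-benzyl-2-oxazolidinone
Product: 11 (4R)-4-benzyl-3-[(4Z,8Z)-9-iodo-5-methyldeca-4,8-dienoyl]-1,3-oxazolidin-2-one, via mixed pivalic anhydride 10 (not isolated)
Conditions: t-BuCOCl, Et3N, THF, −20 °C; then 9, LiCl, −20 °C → rt
Reagents that add atoms: none
Why: N-Acylation of the oxazolidinone through the mixed pivalic anhydride, activated by LiCl and Et3N so that no organolithium base meets the iodoalkene.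

Step 8
Reactants: 11 (4R)-4-benzyl-3-[(4Z,8Z)-9-iodo-5-methyldeca-4,8-dienoyl]-1,3-oxazolidin-2-one
Product: 13 (4R)-4-benzyl-3-[(2R,4Z,8Z)-9-iodo-5-methyl-2-[(phenylsulfanyl)methyl]deca-4,8-dienoyl]-1,3-oxazolidin-2-one, via chlorotitanium enolate 12 (not isolated)
Conditions: TiCl4, i-Pr2NEt, CH2Cl2, 0 °C; then PhSCH2Cl, 0 °C
Reagents that add atoms: chloromethyl phenyl sulfide (ClCSc1ccccc1)
Why: Evans-type alkylation of the chelated Z titanium enolate by the phenylthiomethyl cation equivalent, which attacks the face away from the benzyl group of the (R)-auxiliary and so sets C1 as R while bringing in C14 already bonded to sulfur.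

Step 9
Reactants: 13 (4R)-4-benzyl-3-[(2R,4Z,8Z)-9-iodo-5-methyl-2-[(phenylsulfanyl)methyl]deca-4,8-dienoyl]-1,3-oxazolidin-2-one
Product: 14 methyl (2R,4Z,8Z)-9-iodo-5-methyl-2-[(phenylsulfanyl)methyl]deca-4,8-dienoate
Conditions: MeMgBr, MeOH, CH2Cl2, 0 °C
Reagents that add atoms: methanol (CO)
Why: Transesterification by MeOMgBr at the exocyclic carbonyl frees the auxiliary under almost neutral conditions, so that neither the C1 stereocentre nor the β-phenylthio group is exposed to free alkoxide.

Step 10
Reactants: 14 methyl (2R,4Z,8Z)-9-iodo-5-methyl-2-[(phenylsulfanyl)methyl]deca-4,8-dienoate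
Product: 15 (3R,5Z,9Z)-10-iodo-2,6-dimethyl-3-[(phenylsulfanyl)methyl]undeca-5,9-dien-2-ol
Conditions: MeMgBr, CeCl3, THF, −78 → 0 °C
Reagents that add atoms: methylmagnesium bromide (C[Mg]Br)
Why: Double Grignard addition to the ester, with CeCl3 to suppress enolisation, builds the C15 tertiary carbinol and leaves C1 untouched.

Step 11
Reactants: 15 (3R,5Z,9Z)-10-iodo-2,6-dimethyl-3-[(phenylsulfanyl)methyl]undeca-5,9-dien-2-ol
Product: 16 triethylsilyl ether of 15
Conditions: Et3SiOTf, 2,6-lutidine, CH2Cl2, −78 → 0 °C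
Reagents that add atoms: triethylsilyl trifluoromethanesulfonate (CC[Si](CC)(CC)OS(=O)(=O)C(F)(F)F)
Why: Silylation with the silyl triflate masks the tertiary hydroxyl, which would otherwise quench the alkenyllithium and direct the later vanadium epoxidation to the C3=C4 alkene.

Step 12
Reactants: 17 (R)-glycidol
Product: 18 (S)-4-methoxybenzyl glycidyl ether
Conditions: NaH, 4-MeOC6H4CH2Cl, n-Bu4NI (cat.), DMF, 0 °C → rt
Reagents that add atoms: 4-methoxybenzyl chloride (COc1ccc(CCl)cc1)
Why: Williamson ether synthesis at the primary alkoxide leaves the oxirane stereocentre untouched, the change of descriptor from R to S being only a matter of priority rules.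

Step 13
Reactants: 16 triethylsilyl ether of 15; 18 (S)-4-methoxybenzyl glycidyl ether
Product: 20 (2S,4Z,8Z,11R)-1-[(4-methoxybenzyl)oxy]-4,8,12-trimethyl-11-[(phenylsulfanyl)methyl]-12-[(triethylsilyl)oxy]trideca-4,8-dien-2-ol, via alkenyllithium 19 (not isolated)
Conditions: t-BuLi (2.1 equiv), Et2O, −78 °C; then 18, BF3·OEt2, −78 °C
Reagents that add atoms: none
Why: Iodine–lithium exchange with retention of alkene geometry followed by BF3-promoted SN2 opening at the terminal oxirane carbon forms C8–C9 and carries the glycidyl stereocentre over unchanged as the (10S) carbinol.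

Step 14
Reactants: 20 (10S)-homoallylic alcohol sulfide
Product: 21 (10S)-homoallylic alcohol sulfone
Conditions: (NH4)6Mo7O24·4H2O (cat.), 30% H2O2, EtOH, 0 °C → rt
Reagents that add atoms: hydrogen peroxide (OO)
Why: Molybdate-catalysed oxidation of the sulfide by H2O2 is much faster than epoxidation of isolated trisubstituted alkenes and gives the sulfone, so that sulfur no longer consumes oxidant in the next step.

Step 15
Reactants: 21 (10S)-homoallylic alcohol sulfone
Product: 22 (7S,8R,10S)-epoxy alcohol
Conditions: VO(acac)2 (cat.), t-BuOOH, CH2Cl2, 0 °C → rt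
Reagents that add atoms: tert-butyl hydroperoxide (CC(C)(C)OO)
Why: Hydroxyl-directed vanadium-catalysed epoxidation of the homoallylic alcohol, in which the vanadate ester delivers oxygen through a chair-like transition state with the C11 substituent equatorial, is expected to give the 1,3-syn epoxy alcohol, here the (7S,8R) cis-oxirane, while the undirected C3=C4 alkene stays intact.

Step 16
Reactants: 22 (7S,8R,10S)-epoxy alcohol
Product: 23 C10 tert-butyldimethylsilyl ether of 22
Conditions: t-BuMe2SiCl, imidazole, DMF, rt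
Reagents that add atoms: tert-butyldimethylsilyl chloride (CC(C)(C)[Si](C)(C)Cl)
Why: Silyl ether formation at the secondary C10 hydroxyl under mild imidazole conditions that do not open the oxirane.

Step 17
Reactants: 23 C10 tert-butyldimethylsilyl ether of 22
Product: 24 primary C11 alcohol
Conditions: DDQ, CH2Cl2/pH 7 buffer, 0 °C
Reagents that add atoms: none
Why: Oxidative cleavage of the 4-methoxybenzyl ether by DDQ through the benzylic oxocarbenium ion frees the primary C11 hydroxyl without touching the silyl ethers, the oxirane or the sulfone.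

Step 18
Reactants: 24 primary C11 alcohol
Product: 25 α-silyloxy C11 aldehyde
Conditions: Dess–Martin periodinane, pyridine, CH2Cl2, 0 °C → rt
Reagents that add atoms: none
Why: Dess–Martin oxidation buffered with pyridine gives the α-silyloxy aldehyde without epimerising C10 or opening the oxirane.

Step 19
Reactants: 25 α-silyloxy C11 aldehyde
Product: 26 (10S,11R)-isopropenyl carbinol
Conditions: CH2=C(CH3)MgBr, THF, −78 °C
Reagents that add atoms: isopropenylmagnesium bromide (CC(=C)[Mg]Br)
Why: Grignard addition under Felkin–Anh control, the non-chelating silyloxy group lying anti to the incoming nucleophile, is expected to favour the 10,11-anti alcohol with C11 R; the minor C11 epimer is to be removed by chromatography.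

Step 20
Reactants: 26 (10S,11R)-isopropenyl carbinol
Product: 28 (7S,8R,10S,11S)-bis-oxirane mono-sulfone with free C15 hydroxyl, via allylic mesylate 27 (not isolated)
Conditions: MsCl, Et3N, THF, −20 °C; then n-Bu4NF, 0 °C → rt
Reagents that add atoms: none
Why: Mesylation of the allylic hydroxyl then fluoride desilylation lets the C10 alkoxide displace the C11 mesylate in a 3-exo-tet SN2 closure with inversion at C11 and retention at C10, which gives the trans (10S,11S) vinyl oxirane, and excess fluoride also removes the tertiary triethylsilyl group.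

Step 21
Reactants: 28 (7S,8R,10S,11S)-bis-oxirane mono-sulfone with free C15 hydroxyl
Product: 30 open-chain C14 bis(phenylsulfonyl) bis-oxirane, via dilithiated sulfone 29 (not isolated)
Conditions: LiN(iPr)2 (3.2 equiv), THF, −78 °C; then PhSO2F, −78 → −40 °C
Reagents that add atoms: benzenesulfonyl fluoride (O=S(=O)(F)c1ccccc1)
Why: C-Sulfonylation of the α-sulfonyl carbanion by the sulfonyl fluoride, which transfers PhSO2 without halogenating the carbanion, gives the geminal bis-sulfone; three equivalents of base cover the hydroxyl, the first deprotonation and the more acidic product, and −78 °C keeps the carbanion from attacking either oxirane.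

Step 22
Reactants: 30 open-chain C14 bis(phenylsulfonyl) bis-oxirane
Product: 31 14,14-bis(phenylsulfonyl) macrocyclic (10S)-allylic alcohol
Conditions: Pd2(dba)3·CHCl3 (5 mol %), P(OiPr)3 (40 mol %), THF, reflux, slow addition of 30, high dilution
Reagents that add atoms: none
Why: Zerovalent palladium coordinates the isopropenyl alkene anti to the allylic C11–O bond and ionises the strained oxirane to a π-allyl complex over C11–C13 that carries a C10 alkoxide, and this alkoxide removes the acidic C14 proton so that the bis-sulfonyl carbanion arises only beside the electrophile and no external base is needed. The closest known reaction type is the Tsuji–Trost alkylation of vinyl epoxides by bis-sulfone pronucleophiles under neutral conditions at high dilution. The 14-membered ring closes by attack of C14 on the unsubstituted allyl terminus C13 (1,4-addition with the whole allyl unit inside the ring, an endo mode), whereas attack on C11 would give the more strained 12-membered ring through a more congested bond. No stereocentre is created, since C14 bears two identical sulfonyl groups and C11 becomes trigonal, and C10 keeps its S configuration because its C–O bond is never broken. The E geometry of C11=C12 follows from the syn π-allyl complex formed from the trans oxirane, in which the C10 substituent lies trans to C13. The step needs C13 over C11 attack and carbon over oxygen alkylation, which the steric bias of the termini, the distal alkoxide and the soft carbanion should secure, while the non-allylic C7–C8 oxirane is not ionised.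

Step 23
Reactants: 31 14,14-bis(phenylsulfonyl) macrocyclic (10S)-allylic alcohol
Product: 32 macrocyclic C10,C15-diol
Conditions: 6% Na(Hg), Na2HPO4, MeOH/THF, −20 °C → rt
Reagents that add atoms: none
Why: Reductive desulfonylation by electron transfer from sodium amalgam cleaves both C–S bonds at C14 in turn, the phosphate buffer keeping the methanol from becoming basic enough to open the oxirane.

Step 24
Reactants: 32 macrocyclic C10,C15-diol
Product: 33 CNP0254503.1
Conditions: Ac2O, pyridine, CH2Cl2, rt
Reagents that add atoms: acetic anhydride (CC(=O)OC(C)=O)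
Why: Acylation with Ac2O in pyridine without a nucleophilic catalyst esterifies the secondary allylic C10 hydroxyl and leaves the hindered tertiary C15 hydroxyl free.

**Compound list**

1 | neryl acetate, (2Z)-3,7-dimethylocta-2,6-dien-1-yl acetate | CC(C)=CCC/C(C)=C\COC(C)=O | starting material
2 | secondary ozonide of 1 at the isopropylidene alkene (3,3-dimethyl-1,2,4-trioxolane carrying the (3Z)-5-acetoxy-3-methylpent-3-enyl chain at C5) | CC1(C)OOC(CC/C(C)=C\COC(C)=O)O1 | intermediate
3 | (2Z)-3-methyl-6-oxohex-2-en-1-yl acetate | O=CCC/C(C)=C\COC(C)=O | intermediate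
4 | (2Z,6Z)-7-iodo-3-methylocta-2,6-dien-1-yl acetate | C/C(I)=C/CC/C(C)=C\COC(C)=O | intermediate
5 | (2Z,6Z)-7-iodo-3-methylocta-2,6-dien-1-ol | C/C(I)=C/CC/C(C)=C\CO | intermediate
6 | (2Z,6Z)-1-bromo-7-iodo-3-methylocta-2,6-diene | C/C(I)=C/CC/C(C)=C\CBr | intermediate
7 | ethyl (4Z,8Z)-9-iodo-5-methyldeca-4,8-dienoate | CCOC(=O)CC/C=C(/C)CC/C=C(/C)I | intermediate
8 | (4Z,8Z)-9-iodo-5-methyldeca-4,8-dienoic acid | OC(=O)CC/C=C(/C)CC/C=C(/C)I | intermediate
9 | (R)-4-benzyl-2-oxazolidinone | O=C1N[C@H](Cc2ccccc2)CO1 | starting material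
10 | mixed anhydride of 8 with pivalic acid | CC(C)(C)C(=O)OC(=O)CC/C=C(/C)CC/C=C(/C)I | intermediate
11 | (4R)-4-benzyl-3-[(4Z,8Z)-9-iodo-5-methyldeca-4,8-dienoyl]-1,3-oxazolidin-2-one | O=C1OC[C@@H](Cc2ccccc2)N1C(=O)CC/C=C(/C)CC/C=C(/C)I | intermediate
12 | chlorotitanium (TiCl3) Z-enolate of 11 | Cl[Ti](Cl)(Cl)O/C(=C\C/C=C(/C)CC/C=C(/C)I)N1C(=O)OC[C@H]1Cc1ccccc1 | intermediate
13 | (4R)-4-benzyl-3-[(2R,4Z,8Z)-9-iodo-5-methyl-2-[(phenylsulfanyl)methyl]deca-4,8-dienoyl]-1,3-oxazolidin-2-one | O=C1OC[C@@H](Cc2ccccc2)N1C(=O)[C@H](CSc1ccccc1)C/C=C(/C)CC/C=C(/C)I | intermediate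
14 | methyl (2R,4Z,8Z)-9-iodo-5-methyl-2-[(phenylsulfanyl)methyl]deca-4,8-dienoate | COC(=O)[C@H](CSc1ccccc1)C/C=C(/C)CC/C=C(/C)I | intermediate
15 | (3R,5Z,9Z)-10-iodo-2,6-dimethyl-3-[(phenylsulfanyl)methyl]undeca-5,9-dien-2-ol | CC(C)(O)[C@H](CSc1ccccc1)C/C=C(/C)CC/C=C(/C)I | intermediate
16 | triethylsilyl ether of 15 | CC[Si](CC)(CC)OC(C)(C)[C@H](CSc1ccccc1)C/C=C(/C)CC/C=C(/C)I | intermediate
17 | (R)-glycidol | C1O[C@@H]1CO | starting material
18 | (S)-4-methoxybenzyl glycidyl ether, (2S)-2-{[(4-methoxybenzyl)oxy]methyl}oxirane | COc1ccc(COC[C@@H]2CO2)cc1 | intermediate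
19 | alkenyllithium from 16 (lithium in place of iodine at C8, Z geometry kept) | [Li]/C(C)=C\CC/C(C)=C\C[C@@H](CSc1ccccc1)C(C)(C)O[Si](CC)(CC)CC | intermediate
20 | (2S,4Z,8Z,11R)-1-[(4-methoxybenzyl)oxy]-4,8,12-trimethyl-11-[(phenylsulfanyl)methyl]-12-[(triethylsilyl)oxy]trideca-4,8-dien-2-ol (cembrane locants: 10S alcohol, 7Z, 3Z, 1R) | COc1ccc(COC[C@@H](O)C/C(C)=C\CC/C(C)=C\C[C@@H](CSc2ccccc2)C(C)(C)O[Si](CC)(CC)CC)cc1 | intermediate
21 | (2S,4Z,8Z,11R)-1-[(4-methoxybenzyl)oxy]-4,8,12-trimethyl-11-[(phenylsulfonyl)methyl]-12-[(triethylsilyl)oxy]trideca-4,8-dien-2-ol | COc1ccc(COC[C@@H](O)C/C(C)=C\CC/C(C)=C\C[C@@H](CS(=O)(=O)c2ccccc2)C(C)(C)O[Si](CC)(CC)CC)cc1 | intermediate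
22 | (7S,8R)-cis-epoxide of 21 with the (10S) hydroxyl 1,3-syn to the oxirane oxygen; C11 4-methoxybenzyl ether, 3Z alkene, (1R), C14 sulfone, C15 triethylsilyl ether | COc1ccc(COC[C@@H](O)C[C@@]2(C)O[C@H]2CC/C(C)=C\C[C@@H](CS(=O)(=O)c3ccccc3)C(C)(C)O[Si](CC)(CC)CC)cc1 | intermediate
23 | C10 tert-butyldimethylsilyl ether of 22 | COc1ccc(COC[C@@H](O[Si](C)(C)C(C)(C)C)C[C@@]2(C)O[C@H]2CC/C(C)=C\C[C@@H](CS(=O)(=O)c3ccccc3)C(C)(C)O[Si](CC)(CC)CC)cc1 | intermediate
24 | primary C11 alcohol (10S silyl ether, 7S,8R oxirane, 3Z, 1R, C14 sulfone, C15 triethylsilyl ether) | OC[C@@H](O[Si](C)(C)C(C)(C)C)C[C@@]1(C)O[C@H]1CC/C(C)=C\C[C@@H](CS(=O)(=O)c1ccccc1)C(C)(C)O[Si](CC)(CC)CC | intermediate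
25 | C11 aldehyde with (10S) tert-butyldimethylsilyloxy group | O=C[C@@H](O[Si](C)(C)C(C)(C)C)C[C@@]1(C)O[C@H]1CC/C(C)=C\C[C@@H](CS(=O)(=O)c1ccccc1)C(C)(C)O[Si](CC)(CC)CC | intermediate
26 | (10S,11R)-isopropenyl carbinol (10,11-anti; C10 silyl ether, free C11 hydroxyl) | C=C(C)[C@@H](O)[C@@H](O[Si](C)(C)C(C)(C)C)C[C@@]1(C)O[C@H]1CC/C(C)=C\C[C@@H](CS(=O)(=O)c1ccccc1)C(C)(C)O[Si](CC)(CC)CC | intermediate
27 | C11 methanesulfonate of 26 | C=C(C)[C@@H](OS(C)(=O)=O)[C@@H](O[Si](C)(C)C(C)(C)C)C[C@@]1(C)O[C@H]1CC/C(C)=C\C[C@@H](CS(=O)(=O)c1ccccc1)C(C)(C)O[Si](CC)(CC)CC | intermediate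
28 | open-chain C14 phenyl sulfone with (10S,11S)-trans isopropenyl oxirane, (7S,8R)-cis oxirane, 3Z alkene, (1R) and free C15 hydroxyl | C=C(C)[C@@H]1O[C@H]1C[C@@]2(C)O[C@H]2CC/C(C)=C\C[C@@H](CS(=O)(=O)c3ccccc3)C(C)(C)O | intermediate
29 | C14-lithio lithium alkoxide of 28 | C=C(C)[C@@H]1O[C@H]1C[C@@]2(C)O[C@H]2CC/C(C)=C\C[C@@H](C([Li])S(=O)(=O)c3ccccc3)C(C)(C)O[Li] | intermediate
30 | open-chain C14 bis(phenylsulfonyl) compound with (7S,8R)-cis oxirane and (10S,11S)-isopropenyl oxirane, 3Z, 1R, free C15 hydroxyl | C=C(C)[C@@H]1O[C@H]1C[C@@]2(C)O[C@H]2CC/C(C)=C\C[C@@H](C(S(=O)(=O)c3ccccc3)S(=O)(=O)c3ccccc3)C(C)(C)O | intermediate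
31 | 14,14-bis(phenylsulfonyl) macrocyclic (10S)-allylic alcohol (11E, 3Z, 7S,8R oxirane, 1R) | O[C@@H]1/C=C(\C)CC(S(=O)(=O)c3ccccc3)(S(=O)(=O)c3ccccc3)[C@@H](C(C)(C)O)C/C=C(/C)CC[C@@H]2O[C@]2(C)C1 | intermediate
32 | macrocyclic C10,C15-diol (1R,3Z,7S,8R,10S,11E) | O[C@@H]1/C=C(\C)CC[C@@H](C(C)(C)O)C/C=C(/C)CC[C@@H]2O[C@]2(C)C1 | intermediate
33 | CNP0254503.1, C10 acetate of 32 | CC(=O)O[C@@H]1/C=C(\C)CC[C@@H](C(C)(C)O)C/C=C(/C)CC[C@@H]2O[C@]2(C)C1 | target

**Step count and risks**

Total steps: 24. Longest linear sequence: 23 steps (1 to 33 through steps 1–11 and 13–24; step 12 is the only branch).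

Steps most likely to fail:

Step 22 (key step). Ring closure may be outrun by β-hydride elimination of the π-allyl intermediate to a dienol or enone, or by intermolecular alkylation, because the attacking C14 carbanion is tertiary and sits next to the branched C1. The fallback sets out from 26. Thionyl chloride in ether, with 2,6-di-tert-butylpyridine as acid scavenger, should chlorinate with allylic transposition (SNi′) to the E primary allylic chloride F1. KN(SiMe3)2 in THF at high dilution then generates the less hindered secondary α-sulfonyl carbanion at C14, whose intramolecular SN2 alkylation at C13 closes the 14-membered ring as the macrocyclic mono-sulfone F2. Sodium amalgam removes the sulfone to give the macrocyclic bis-silyl ether F3, and n-Bu4NF cleaves both silyl ethers, which returns to the route at 32.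

Step 15. Oxygen may be delivered to the wrong alkene face, or with low face selectivity, if this trisubstituted Z-alkene does not follow the chair-like vanadate arrangement. The fallback sets out from 21. The C10 hydroxyl is converted with NaN(SiMe3)2 and Boc2O into the tert-butyl carbonate F4. IBr at low temperature should then induce iodocarbonate cyclisation, the carbonyl oxygen attacking C8 anti to the iodonium ion, to give the six-membered cyclic iodocarbonate F5 with the 1,3-syn relationship. K2CO3 in methanol cleaves the carbonate and the C8 alkoxide displaces iodide at C7 with inversion, which returns to the route at 22.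

Step 19. Facial selectivity of the Grignard addition to the α-silyloxy aldehyde may be low, which would erode the C11 configuration needed for the trans oxirane. The fallback sets out from 25. The addition is run without regard to selectivity, and the mixture of 26 and its C11 epimer F6 is oxidised with Dess–Martin periodinane to the isopropenyl ketone F7. Corey–Bakshi–Shibata reduction with the (R)-2-methyl oxazaborolidine and BH3·SMe2, in which the isopropenyl group acts as the large substituent, should then set C11 under reagent control and return to the route at 26.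

Further compounds
F1 | step 22 | E primary allylic chloride (C13 chloride, E C11=C12 alkene, 10S silyl ether, C14 mono-sulfone, C15 triethylsilyl ether) | ClC/C(C)=C/[C@@H](O[Si](C)(C)C(C)(C)C)C[C@@]1(C)O[C@H]1CC/C(C)=C\C[C@@H](CS(=O)(=O)c1ccccc1)C(C)(C)O[Si](CC)(CC)CC
F2 | step 22 | macrocyclic C14 mono(phenylsulfonyl) bis-silyl ether (C14 epimers) | CC(C)(C)[Si](C)(C)O[C@@H]1/C=C(\C)CC(S(=O)(=O)c3ccccc3)[C@@H](C(C)(C)O[Si](CC)(CC)CC)C/C=C(/C)CC[C@@H]2O[C@]2(C)C1
F3 | step 22 | macrocyclic bis-silyl ether of 32 | CC(C)(C)[Si](C)(C)O[C@@H]1/C=C(\C)CC[C@@H](C(C)(C)O[Si](CC)(CC)CC)C/C=C(/C)CC[C@@H]2O[C@]2(C)C1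
F4 | step 15 | C10 tert-butyl carbonate of 21 | COc1ccc(COC[C@@H](OC(=O)OC(C)(C)C)C/C(C)=C\CC/C(C)=C\C[C@@H](CS(=O)(=O)c2ccccc2)C(C)(C)O[Si](CC)(CC)CC)cc1
F5 | step 15 | six-membered cyclic carbonate across C8 and C10 with iodine at C7 | COc1ccc(COC[C@@H]2C[C@](C)([C@H](I)CC/C(C)=C\C[C@@H](CS(=O)(=O)c3ccccc3)C(C)(C)O[Si](CC)(CC)CC)OC(=O)O2)cc1
F6 | step 19 | C11 epimer of 26, (10S,11S)-isopropenyl carbinol | C=C(C)[C@H](O)[C@@H](O[Si](C)(C)C(C)(C)C)C[C@@]1(C)O[C@H]1CC/C(C)=C\C[C@@H](CS(=O)(=O)c1ccccc1)C(C)(C)O[Si](CC)(CC)CC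
F7 | step 19 | C11 isopropenyl ketone with (10S) silyloxy group | C=C(C)C(=O)[C@@H](O[Si](C)(C)C(C)(C)C)C[C@@]1(C)O[C@H]1CC/C(C)=C\C[C@@H](CS(=O)(=O)c1ccccc1)C(C)(C)O[Si](CC)(CC)CC
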